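The route disconnects the C3=C4 double bond of the furan-2,5-dione ring, whose two carbons are both α to the ring carbonyls C2 and C5 and so have like polarity. Polarity is reversed by carrying the side-chain carbon as the ketone of an α-keto acid. The butenyl-bearing carbon is the α-carbon of an (E)-hex-3-enoyl unit, acidified by its β,γ-alkene. In one operation the keto acid is acylated to a mixed anhydride (the ring's own C–O–C tether), cyclises by intramolecular aldol addition and dehydrates, giving the anhydride ring and the conjugated diene. The precursor is an open-chain α-keto acid triester that already holds both stereocentres and the (Z)-enoate.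

Key step: step 14

Assumption: compounds 1 and 8 are bought, and the enantiomer of the ferrocenyl diphosphine in step 2 is the one that gives the (4R) product (its antipode is used if the sense of induction proves opposite).

Step 1
Reactants: 1 methyl 2-[(tert-butyldimethylsilyl)oxy]acetate; 2 (E)-1,4-dibromobut-2-ene
Product: 4 methyl (E)-6-bromo-2-[(tert-butyldimethylsilyl)oxy]hex-4-enoate (racemic), via lithium ester enolate 3 (not isolated)
Conditions: LiN(iPr)2, THF, –78 °C; then 2 (3 equiv), DMPU, –78 → –40 °C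
Reagents that add atoms: none
Why: Enolate alkylation (SN2) of the O-silyl glycolate enolate by the primary allylic bromide should give the monoalkylated ester, the excess of dibromide suppressing double alkylation; the C2 centre forms racemic and is erased in step 11.

Step 2
Reactants: 4 methyl (E)-6-bromo-2-[(tert-butyldimethylsilyl)oxy]hex-4-enoate
Product: 5 methyl (4R)-2-[(tert-butyldimethylsilyl)oxy]-4-ethylhex-5-enoate (both C2 epimers)
Conditions: EtMgBr (1.3 equiv, slow addition), CuBr·SMe2 (5 mol %), Taniaphos ligand 1-{(dimethylamino)[2-(diphenylphosphino)phenyl]methyl}-2-(diphenylphosphino)ferrocene (6 mol %), CH2Cl2, –75 °C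
Reagents that add atoms: ethylmagnesium bromide, CC[Mg]Br
Why: Copper-catalysed asymmetric allylic alkylation (SN2′) should deliver ethyl to the γ-carbon of the allylic bromide with transposition of the alkene, the chiral copper–diphosphine complex setting the C4 stereocentre under catalyst control while the low temperature spares the ester.

Step 3
Reactants: 5 methyl (4R)-2-[(tert-butyldimethylsilyl)oxy]-4-ethylhex-5-enoate
Product: 7 methyl (4R)-2-[(tert-butyldimethylsilyl)oxy]-4-formylhexanoate, via secondary ozonide 6 (not isolated)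
Conditions: O3, CH2Cl2, –78 °C; then PPh3, –78 °C → rt
Reagents that add atoms: ozone, [O-][O+]=O
Why: Ozonolysis with reductive work-up should cleave the only alkene to the aldehyde under neutral conditions that leave the adjacent stereocentre untouched; the aldehyde is used at once.

Step 4
Reactants: 8 D-glutamic acid 5-tert-butyl ester
Product: 9 (R)-5-tert-butoxy-2-hydroxy-5-oxopentanoic acid
Conditions: NaNO2, AcOH/H2O, 0 °C → rt
Reagents that add atoms: water, O
Why: Diazotisation of the α-amino acid should proceed with net retention through the α-lactone (double inversion by carboxylate participation), so the (R) centre of the D-amino acid is carried into the α-hydroxy acid.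

Step 5
Reactants: 9 (R)-5-tert-butoxy-2-hydroxy-5-oxopentanoic acid
Product: 10 di-tert-butyl (R)-2-hydroxypentanedioate
Conditions: tert-butyl 2,2,2-trichloroacetimidate, CH2Cl2/cyclohexane, rt
Reagents that add atoms: tert-butyl 2,2,2-trichloroacetimidate, CC(C)(C)OC(=N)C(Cl)(Cl)Cl
Why: Imidate esterification, promoted by the substrate acid itself, should form the tert-butyl ester without etherifying the secondary alcohol or touching the stereocentre.

Step 6
Reactants: 10 di-tert-butyl (R)-2-hydroxypentanedioate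
Product: 11 di-tert-butyl (R)-2-(trifluoromethylsulfonyloxy)pentanedioate
Conditions: Tf2O, 2,6-lutidine, CH2Cl2, –78 °C
Reagents that add atoms: trifluoromethanesulfonic anhydride, O=S(=O)(OS(=O)(=O)C(F)(F)F)C(F)(F)F
Why: O-Sulfonylation of the α-hydroxy ester with a hindered base at low temperature should give the α-triflate with the C–O bond and configuration intact.

Step 7
Reactants: 12 diphenyl phosphite; 13 tert-butyl bromoacetate
Product: 14 tert-butyl 2-(diphenoxyphosphoryl)acetate
Conditions: Et3N, CH2Cl2, 0 °C → rt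
Reagents that add atoms: none
Why: Michaelis–Becker alkylation of the P–H phosphite by the α-bromo ester should give the diaryl phosphonoacetate needed for a Z-selective olefination.

Step 8
Reactants: 14 tert-butyl 2-(diphenoxyphosphoryl)acetate; 11 di-tert-butyl (R)-2-(trifluoromethylsulfonyloxy)pentanedioate
Product: 16 tri-tert-butyl (2S)-1-(diphenoxyphosphoryl)butane-1,2,4-tricarboxylate (both C1 epimers), via sodium phosphonoacetate carbanion 15 (not isolated)
Conditions: NaH, THF, 0 °C; then 11, –78 → 0 °C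
Reagents that add atoms: none
Why: SN2 alkylation of the soft phosphonoacetate carbanion by the α-triflyloxy ester should proceed with clean inversion, turning the (R) carbinol carbon into the required configuration at C2; the phosphorus-bearing carbon is an irrelevant mixture.

Step 9
Reactants: 16 tri-tert-butyl (2S)-1-(diphenoxyphosphoryl)butane-1,2,4-tricarboxylate; 7 methyl (4R)-2-[(tert-butyldimethylsilyl)oxy]-4-formylhexanoate
Product: 18 10-tert-butyl 1-methyl (4R,5Z,7R)-6,7-bis(tert-butoxycarbonyl)-2-[(tert-butyldimethylsilyl)oxy]-4-ethyldec-5-enedioate (both C2 epimers), via sodium phosphonate carbanion 17 (not isolated)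
Conditions: NaH (0.95 equiv), THF, 0 °C; then 7, –78 → 0 °C
Reagents that add atoms: none
Why: In the Ando variant of the Horner–Wadsworth–Emmons reaction the diaryl phosphonate should collapse kinetically to the (Z)-trisubstituted enoate (ester cis to the alkyl chain), a preference reinforced by the branched α-substituent, while the slight deficit of base and the low temperature protect both α-stereocentres.

Step 10
Reactants: 18 the silyl ether from step 9
Product: 19 10-tert-butyl 1-methyl (4R,5Z,7R)-6,7-bis(tert-butoxycarbonyl)-4-ethyl-2-hydroxydec-5-enedioate (both C2 epimers)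
Conditions: HF·pyridine, pyridine, THF, 0 °C → rt
Reagents that add atoms: none
Why: Fluoride-mediated desilylation should free the secondary alcohol, the tert-butyl esters and the enoate being inert to buffered HF·pyridine.

Step 11
Reactants: 19 the α-hydroxy ester from step 10
Product: 20 10-tert-butyl 1-methyl (4R,5Z,7R)-6,7-bis(tert-butoxycarbonyl)-4-ethyl-2-oxodec-5-enedioate
Conditions: Dess–Martin periodinane, CH2Cl2, 0 °C → rt
Reagents that add atoms: none
Why: Dess–Martin oxidation of the α-hydroxy ester should give the α-keto ester under near-neutral conditions, converging the two C2 epimers to one compound.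

Step 12
Reactants: 20 the α-keto methyl ester from step 11
Product: 21 (4R,5Z,7R)-10-tert-butoxy-6,7-bis(tert-butoxycarbonyl)-4-ethyl-2,10-dioxodec-5-enoic acid
Conditions: LiOH (1.1 equiv), THF/H2O, 0 °C; then 1 M HCl to pH 3
Reagents that add atoms: lithium hydroxide, [Li+].[OH-]
Why: Chemoselective saponification should occur within minutes at the highly electrophilic α-keto methyl ester, while the hindered tert-butyl esters and the C7 stereocentre are left alone at 0 °C.

Step 13
Reactants: 22 (E)-hex-3-enoic acid (two molecules)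
Product: 23 (E)-hex-3-enoic anhydride
Conditions: DCC (0.5 equiv), CH2Cl2, 0 °C → rt
Reagents that add atoms: none
Why: Carbodiimide dehydration of two molecules of acid should give the symmetrical anhydride without moving the β,γ-alkene.

Step 14
Reactants: 21 the α-keto acid from step 12; 23 (E)-hex-3-enoic anhydride
Product: 26 tri-tert-butyl (3R,4Z,6R)-7-{4-[(E)-but-1-en-1-yl]-2,5-dioxo-2,5-dihydrofuran-3-yl}-6-ethylhept-4-ene-1,3,4-tricarboxylate, via mixed anhydride 24 (not isolated), via hydroxysuccinic anhydride aldol adduct 25 (not isolated)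
Conditions: 23 (3 equiv), Et3N (4 equiv), THF, 0 → 60 °C; then dilute aqueous HCl
Reagents that add atoms: none
Why: Proposed new method: the carboxylate of 21 should exchange with 23 to the mixed anhydride 24, triethylamine should remove the α-proton of the hex-3-enoyl part (acidified by the anhydride carbonyl and the β,γ-alkene), and the dienolate α-carbon should add to the adjacent ketone to give 25, whose tertiary alkoxide is acylated by excess 23 and lost by E1cB elimination to the tetrasubstituted ring alkene. The closest known reactions are the Perkin condensation of arylglyoxylic acids with arylacetic acids to diarylmaleic anhydrides and the base-mediated cyclisation of α-acyloxy ketones to butenolides; an aliphatic α-keto acid with an alk-3-enoic anhydride has no precedent. The five-membered anhydride ring closes in a 5-(enolendo)-exo-trig aldol mode, formally disfavoured by Baldwin's enolate rules but routinely realised in the butenolide cyclisations just named. No stereocentre is created: the two transient sp3 centres of 25 are erased by the elimination, the (E)-alkene of the butenyl group is carried over from 23, and the two existing stereocentres lie outside the reacting atoms. The step needs enolisation at the hexenoyl α-carbon in preference to the keto acid CH2 and the ester α-carbon at C3, which the higher acidity of an anhydride α-proton flanked by an alkene and the mild amine base should secure; attack through the α- and not the γ-carbon of the dienolate is enforced by the five-membered ring, and conjugation of the new alkene with both carbonyls and the diene drives the dehydration.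

Step 15
Reactants: 26 the tri-tert-butyl ester from step 14
Product: 27 (3R,4Z,6R)-7-{4-[(E)-but-1-en-1-yl]-2,5-dioxo-2,5-dihydrofuran-3-yl}-6-ethylhept-4-ene-1,3,4-tricarboxylic acid (CNP0256274.1)
Conditions: TFA/CH2Cl2 (1:2), 0 °C → rt
Reagents that add atoms: none
Why: Acidolysis of the three tert-butyl esters (loss of isobutene) should free the triacid, the dialkylmaleic anhydride being stable to anhydrous acid and no base touching the epimerisable C3 centre.

Compound list
1 | methyl 2-[(tert-butyldimethylsilyl)oxy]acetate | COC(=O)CO[Si](C)(C)C(C)(C)C | starting material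
2 | (E)-1,4-dibromobut-2-ene | BrC/C=C/CBr | starting material
3 | lithium enolate of 1 | [Li+].[O-]C(OC)=CO[Si](C)(C)C(C)(C)C | intermediate
4 | methyl (E)-6-bromo-2-[(tert-butyldimethylsilyl)oxy]hex-4-enoate (racemic) | COC(=O)C(O[Si](C)(C)C(C)(C)C)C/C=C/CBr | intermediate
5 | methyl (4R)-2-[(tert-butyldimethylsilyl)oxy]-4-ethylhex-5-enoate (both C2 epimers) | COC(=O)C(O[Si](C)(C)C(C)(C)C)C[C@H](C=C)CC | intermediate
6 | methyl (4R)-2-[(tert-butyldimethylsilyl)oxy]-4-(1,2,4-trioxolan-3-yl)hexanoate | COC(=O)C(O[Si](C)(C)C(C)(C)C)C[C@H](C1OCOO1)CC | intermediate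
7 | methyl (4R)-2-[(tert-butyldimethylsilyl)oxy]-4-formylhexanoate (both C2 epimers) | COC(=O)C(O[Si](C)(C)C(C)(C)C)C[C@H](C=O)CC | intermediate
8 | D-glutamic acid 5-tert-butyl ester, (R)-2-amino-5-tert-butoxy-5-oxopentanoic acid | N[C@H](CCC(=O)OC(C)(C)C)C(=O)O | starting material
9 | (R)-5-tert-butoxy-2-hydroxy-5-oxopentanoic acid | O[C@H](CCC(=O)OC(C)(C)C)C(=O)O | intermediate
10 | di-tert-butyl (R)-2-hydroxypentanedioate | O[C@H](CCC(=O)OC(C)(C)C)C(=O)OC(C)(C)C | intermediate
11 | di-tert-butyl (R)-2-(trifluoromethylsulfonyloxy)pentanedioate | FC(F)(F)S(=O)(=O)O[C@H](CCC(=O)OC(C)(C)C)C(=O)OC(C)(C)C | intermediate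
12 | diphenyl phosphite | O=[PH](Oc1ccccc1)Oc1ccccc1 | starting material
13 | tert-butyl bromoacetate | CC(C)(C)OC(=O)CBr | starting material
14 | tert-butyl 2-(diphenoxyphosphoryl)acetate | CC(C)(C)OC(=O)CP(=O)(Oc1ccccc1)Oc1ccccc1 | intermediate
15 | sodium carbanion of 14 | [Na+].CC(C)(C)OC(=O)[CH-]P(=O)(Oc1ccccc1)Oc1ccccc1 | intermediate
16 | tri-tert-butyl (2S)-1-(diphenoxyphosphoryl)butane-1,2,4-tricarboxylate (both C1 epimers) | CC(C)(C)OC(=O)C(P(=O)(Oc1ccccc1)Oc1ccccc1)[C@@H](CCC(=O)OC(C)(C)C)C(=O)OC(C)(C)C | intermediate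
17 | sodium carbanion of 16 | [Na+].CC(C)(C)OC(=O)[C-](P(=O)(Oc1ccccc1)Oc1ccccc1)[C@@H](CCC(=O)OC(C)(C)C)C(=O)OC(C)(C)C | intermediate
18 | 10-tert-butyl 1-methyl (4R,5Z,7R)-6,7-bis(tert-butoxycarbonyl)-2-[(tert-butyldimethylsilyl)oxy]-4-ethyldec-5-enedioate | COC(=O)C(O[Si](C)(C)C(C)(C)C)C[C@H](/C=C(\C(=O)OC(C)(C)C)[C@@H](CCC(=O)OC(C)(C)C)C(=O)OC(C)(C)C)CC | intermediate
19 | 10-tert-butyl 1-methyl (4R,5Z,7R)-6,7-bis(tert-butoxycarbonyl)-4-ethyl-2-hydroxydec-5-enedioate | COC(=O)C(O)C[C@H](/C=C(\C(=O)OC(C)(C)C)[C@@H](CCC(=O)OC(C)(C)C)C(=O)OC(C)(C)C)CC | intermediate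
20 | 10-tert-butyl 1-methyl (4R,5Z,7R)-6,7-bis(tert-butoxycarbonyl)-4-ethyl-2-oxodec-5-enedioate | COC(=O)C(=O)C[C@H](/C=C(\C(=O)OC(C)(C)C)[C@@H](CCC(=O)OC(C)(C)C)C(=O)OC(C)(C)C)CC | intermediate
21 | (4R,5Z,7R)-10-tert-butoxy-6,7-bis(tert-butoxycarbonyl)-4-ethyl-2,10-dioxodec-5-enoic acid | OC(=O)C(=O)C[C@H](/C=C(\C(=O)OC(C)(C)C)[C@@H](CCC(=O)OC(C)(C)C)C(=O)OC(C)(C)C)CC | intermediate
22 | (E)-hex-3-enoic acid | CC/C=C/CC(=O)O | starting material
23 | (E)-hex-3-enoic anhydride | CC/C=C/CC(=O)OC(=O)C/C=C/CC | intermediate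
24 | mixed anhydride of 21 with (E)-hex-3-enoic acid | CC/C=C/CC(=O)OC(=O)C(=O)C[C@H](/C=C(\C(=O)OC(C)(C)C)[C@@H](CCC(=O)OC(C)(C)C)C(=O)OC(C)(C)C)CC | intermediate
25 | tri-tert-butyl (3R,4Z,6R)-7-{4-[(E)-but-1-en-1-yl]-3-hydroxy-2,5-dioxooxolan-3-yl}-6-ethylhept-4-ene-1,3,4-tricarboxylate (ring centres undefined) | CC/C=C/C1C(=O)OC(=O)C1(O)C[C@H](/C=C(\C(=O)OC(C)(C)C)[C@@H](CCC(=O)OC(C)(C)C)C(=O)OC(C)(C)C)CC | intermediate
26 | tri-tert-butyl (3R,4Z,6R)-7-{4-[(E)-but-1-en-1-yl]-2,5-dioxo-2,5-dihydrofuran-3-yl}-6-ethylhept-4-ene-1,3,4-tricarboxylate | CC/C=C/C1=C(C[C@H](/C=C(\C(=O)OC(C)(C)C)[C@@H](CCC(=O)OC(C)(C)C)C(=O)OC(C)(C)C)CC)C(=O)OC1=O | intermediate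
27 | (3R,4Z,6R)-7-{4-[(E)-but-1-en-1-yl]-2,5-dioxo-2,5-dihydrofuran-3-yl}-6-ethylhept-4-ene-1,3,4-tricarboxylic acid | CC/C=C/C1=C(C[C@H](/C=C(\C(=O)O)[C@@H](CCC(=O)O)C(=O)O)CC)C(=O)OC1=O | target

Total step count: 15. Longest linear sequence: 10 steps (4, 5, 6, 8, 9, 10, 11, 12, 14, 15).

Steps most likely to fail

1. Step 14 (proposed new method). What may go wrong: enolisation and O-acylation on the keto acid side, or breakdown of the mixed anhydride, may outrun the aldol ring closure, and the warm amine may epimerise the C3 ester centre. Fallback, setting out from 19 and returning at 26: the methyl ester is reduced chemoselectively (LiBH4, THF, 0 °C) to the 8,9-diol triester F1. Its primary hydroxyl is acylated with 23 (2,4,6-collidine, CH2Cl2, –40 °C) to the primary hex-3-enoate F2, and Dess–Martin oxidation gives the α-acyloxy ketone F3. DBU in MeCN then closes the same ring carbon–carbon bond by the known intramolecular aldol condensation of α-acyloxy ketones to give the butenolide F4. Silylation (iPr3SiOTf, Et3N) gives the 2-silyloxyfuran F5, dimethyldioxirane in acetone gives the 5-hydroxybutenolide F6, and Dess–Martin oxidation returns to 26.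

2. Step 9. What may go wrong: the hindered phosphonate carbanion may add slowly to the branched aldehyde, Z-selectivity may erode, and prolonged base contact may epimerise the aldehyde α-carbon. Fallback, setting out from 14 and 7 and returning at 18: carbanion 15 is alkylated with (R)-4-benzyl-3-(2-bromoacetyl)oxazolidin-2-one F7 (made from (R)-4-benzyloxazolidin-2-one, n-BuLi and bromoacetyl bromide) to the less hindered imide phosphonate F8. The same Ando olefination with 7 gives the (Z)-alkylidenesuccinate imide F9. Its chlorotitanium enolate (TiCl4, iPr2NEt, CH2Cl2, –78 °C) adds to tert-butyl acrylate on the face away from the benzyl group to give the Michael adduct F10, so the C7 centre is set by the auxiliary after the alkene. LiOH/H2O2 then frees the C7 carboxylic acid F11, and tert-butyl 2,2,2-trichloroacetimidate returns to 18.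

3. Step 2. What may go wrong: the Grignard reagent may attack the ester, direct SN2 substitution may compete with SN2′, or enantioselectivity may be low with the remote ester present. Fallback, setting out from 1 and returning at 5: (S)-4-benzyl-3-(but-3-enoyl)oxazolidin-2-one F12 (from (S)-4-benzyloxazolidin-2-one and but-3-enoic acid via the pivaloyl mixed anhydride) is ethylated at the α-carbon through its sodium dienolate (NaN(SiMe3)2, EtOTf, THF, –78 °C) to (S)-4-benzyl-3-[(S)-2-ethylbut-3-enoyl]oxazolidin-2-one F13, the auxiliary controlling the new centre. Reduction (LiBH4, THF/MeOH, 0 °C) gives (S)-2-ethylbut-3-en-1-ol F14, and Tf2O with 2,6-lutidine gives (S)-2-ethylbut-3-en-1-yl trifluoromethanesulfonate F15. Alkylation of the lithium enolate 3 of 1 with F15 (THF/DMPU, –78 → –20 °C) then gives 5.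

Further compounds
F1 | step 14 | 8,9-diol triester (tri-tert-butyl (3R,4Z,6R)-6-ethyl-8,9-dihydroxynon-4-ene-1,3,4-tricarboxylate) | OCC(O)C[C@H](/C=C(\C(=O)OC(C)(C)C)[C@@H](CCC(=O)OC(C)(C)C)C(=O)OC(C)(C)C)CC
F2 | step 14 | primary hex-3-enoate (tri-tert-butyl (3R,4Z,6R)-6-ethyl-9-[(E)-hex-3-enoyloxy]-8-hydroxynon-4-ene-1,3,4-tricarboxylate) | CC/C=C/CC(=O)OCC(O)C[C@H](/C=C(\C(=O)OC(C)(C)C)[C@@H](CCC(=O)OC(C)(C)C)C(=O)OC(C)(C)C)CC
F3 | step 14 | α-acyloxy ketone (tri-tert-butyl (3R,4Z,6R)-6-ethyl-9-[(E)-hex-3-enoyloxy]-8-oxonon-4-ene-1,3,4-tricarboxylate) | CC/C=C/CC(=O)OCC(=O)C[C@H](/C=C(\C(=O)OC(C)(C)C)[C@@H](CCC(=O)OC(C)(C)C)C(=O)OC(C)(C)C)CC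
F4 | step 14 | butenolide (tri-tert-butyl (3R,4Z,6R)-7-{4-[(E)-but-1-en-1-yl]-5-oxo-2,5-dihydrofuran-3-yl}-6-ethylhept-4-ene-1,3,4-tricarboxylate) | CC/C=C/C1=C(C[C@H](/C=C(\C(=O)OC(C)(C)C)[C@@H](CCC(=O)OC(C)(C)C)C(=O)OC(C)(C)C)CC)COC1=O
F5 | step 14 | 2-silyloxyfuran (tri-tert-butyl (3R,4Z,6R)-7-{4-[(E)-but-1-en-1-yl]-5-[(triisopropylsilyl)oxy]furan-3-yl}-6-ethylhept-4-ene-1,3,4-tricarboxylate) | CC/C=C/c1c(C[C@H](/C=C(\C(=O)OC(C)(C)C)[C@@H](CCC(=O)OC(C)(C)C)C(=O)OC(C)(C)C)CC)coc1O[Si](C(C)C)(C(C)C)C(C)C
F6 | step 14 | 5-hydroxybutenolide (tri-tert-butyl (3R,4Z,6R)-7-{4-[(E)-but-1-en-1-yl]-2-hydroxy-5-oxo-2,5-dihydrofuran-3-yl}-6-ethylhept-4-ene-1,3,4-tricarboxylate) | CC/C=C/C1=C(C[C@H](/C=C(\C(=O)OC(C)(C)C)[C@@H](CCC(=O)OC(C)(C)C)C(=O)OC(C)(C)C)CC)C(O)OC1=O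
F7 | step 9 | (R)-4-benzyl-3-(2-bromoacetyl)oxazolidin-2-one | BrCC(=O)N1C(=O)OC[C@H]1Cc1ccccc1
F8 | step 9 | imide phosphonate (tert-butyl 4-[(R)-4-benzyl-2-oxooxazolidin-3-yl]-2-(diphenoxyphosphoryl)-4-oxobutanoate) | CC(C)(C)OC(=O)C(CC(=O)N1C(=O)OC[C@H]1Cc1ccccc1)P(=O)(Oc1ccccc1)Oc1ccccc1
F9 | step 9 | (Z)-alkylidenesuccinate imide (methyl (4R,5Z)-8-[(R)-4-benzyl-2-oxooxazolidin-3-yl]-6-(tert-butoxycarbonyl)-2-[(tert-butyldimethylsilyl)oxy]-4-ethyl-8-oxooct-5-enoate) | COC(=O)C(O[Si](C)(C)C(C)(C)C)C[C@H](/C=C(\C(=O)OC(C)(C)C)CC(=O)N1C(=O)OC[C@H]1Cc1ccccc1)CC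
F10 | step 9 | Michael adduct (10-tert-butyl 1-methyl (4R,5Z,7R)-7-[(R)-4-benzyl-2-oxooxazolidine-3-carbonyl]-6-(tert-butoxycarbonyl)-2-[(tert-butyldimethylsilyl)oxy]-4-ethyldec-5-enedioate) | COC(=O)C(O[Si](C)(C)C(C)(C)C)C[C@H](/C=C(\C(=O)OC(C)(C)C)[C@@H](CCC(=O)OC(C)(C)C)C(=O)N1C(=O)OC[C@H]1Cc1ccccc1)CC
F11 | step 9 | C7 carboxylic acid ((2R,3Z,5R)-3-(tert-butoxycarbonyl)-2-(3-tert-butoxy-3-oxopropyl)-7-[(tert-butyldimethylsilyl)oxy]-5-ethyl-8-methoxy-8-oxooct-3-enoic acid) | COC(=O)C(O[Si](C)(C)C(C)(C)C)C[C@H](/C=C(\C(=O)OC(C)(C)C)[C@@H](CCC(=O)OC(C)(C)C)C(=O)O)CC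
F12 | step 2 | (S)-4-benzyl-3-(but-3-enoyl)oxazolidin-2-one | C=CCC(=O)N1C(=O)OC[C@@H]1Cc1ccccc1
F13 | step 2 | (S)-4-benzyl-3-[(S)-2-ethylbut-3-enoyl]oxazolidin-2-one | O=C([C@H](C=C)CC)N1C(=O)OC[C@@H]1Cc1ccccc1
F14 | step 2 | (S)-2-ethylbut-3-en-1-ol | OC[C@H](C=C)CC
F15 | step 2 | (S)-2-ethylbut-3-en-1-yl trifluoromethanesulfonate | FC(F)(F)S(=O)(=O)OC[C@H](C=C)CC
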